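## Retrosynthetic overview

1. Building blocks: triacetic acid lactone 1 and benzaldehyde 2 give, through aldol adduct 3, the styrylpyranone 4; benzylacetone 5 and cinnamaldehyde 6 give alnustone 7.
2. Key disconnection, both ring bonds in one catalytic operation: C4–C4a by enantioselective 1,6-conjugate addition of C3 of 4 to the δ-carbon of 7 (open-chain enone 8), then O1–C2 by oxa-Michael closure of the 4-OH onto 8, giving katsumadain A 9.
3. Ring order: the 2-pyranone ring is bought in 1 and carried through unchanged; the dihydropyran ring is the only ring formed, in the last step.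
4. Stereochemistry: C4 is set by the catalyst in the C–C bond formation; C2 is set by thermodynamic control (2,4-trans) in the reversible oxa-Michael closure.

Assumption: the quinine-derived amine is taken to leave open, at the δ-carbon of the extended iminium ion of 7, the same π-face it leaves open at the β-carbon of simple benzylidene ketones (where cyclic 1,3-dicarbonyls give the S adduct), which gives (4S); if the sense proves opposite, the quinidine-derived pseudoenantiomer is used.

## Route

Step 1
Reactants: 1 4-hydroxy-6-methyl-2H-pyran-2-one (triacetic acid lactone); 2 benzaldehyde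
Product: 4 4-hydroxy-6-[(E)-2-phenylethenyl]-2H-pyran-2-one, via aldol adduct 3 (not isolated)
Conditions: commercial LiN(i-Pr)2 solution (2.3 equiv), THF, −78 °C, 1 h; 2 (1.1 equiv), −78 → 0 °C; 2 M HCl quench, extract; crude 3, p-TsOH·H2O (0.2 equiv), toluene/1,4-dioxane, reflux (Dean–Stark)
Reagents that add atoms: none
Why: Dianion aldol addition then acid-catalysed dehydration: the second equivalent of amide base deprotonates the 6-methyl group of the 4-oxido-pyranone, this most basic carbanion adds to 2 to give 3, and acid ionises the benzylic alcohol and eliminates to the fully conjugated E-alkene (thermodynamic geometry), so the carbinol centre of 3 is destroyed and no stereocentre remains.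

Step 2
Reactants: 5 4-phenylbutan-2-one (benzylacetone); 6 (E)-cinnamaldehyde
Product: 7 alnustone [(4E,6E)-1,7-diphenylhepta-4,6-dien-3-one]
Conditions: pyrrolidine (0.3 equiv), AcOH (0.3 equiv), THF, rt → 50 °C
Reagents that add atoms: none
Why: Amine-catalysed Claisen–Schmidt (crossed aldol) condensation: pyrrolidine converts 5 into its less substituted methyl-side enamine, which adds to the iminium ion of the non-enolisable aldehyde 6, and loss of the amine gives the conjugated 4E,6E-dienone under thermodynamic control; no stereocentre is formed.

Step 3
Reactants: 4 4-hydroxy-6-[(E)-2-phenylethenyl]-2H-pyran-2-one; 7 alnustone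
Product: 9 katsumadain A [(2S,4S)-2-(2-oxo-4-phenylbutyl)-4-phenyl-7-[(E)-2-phenylethenyl]-3,4-dihydro-2H,5H-pyrano[4,3-b]pyran-5-one], via 1,6-adduct enone 8 (not isolated)
Conditions: 9-amino-9-deoxy-epi-quinine [(8α,9S)-6'-methoxycinchonan-9-amine] (20 mol%), CF3CO2H (40 mol%), THF, 40 °C, 72 h; recrystallise
Reagents that add atoms: none
Why: Proposed new method: the primary amine condenses with the ketone of 7 to a vinylogous iminium ion whose benzylic δ-carbon is attacked by C3 of 4 on the π-face left open by the catalyst (sets C4 as S); the resulting dienamine is protonated at its γ-carbon to the iminium ion of enone 8, whose β-carbon is attacked 6-exo by the pyranone 4-OH (oxa-Michael), and enamine hydrolysis releases 9 and the catalyst; competing β-attack (1,4-adduct) is reversible by retro-Michael from its enamine whereas the δ-adduct is drained by ring closure, and the ring closure is itself reversible, so C2 settles under thermodynamic control as the 2,4-trans isomer (C4-phenyl pseudoaxial away from the C5 carbonyl, C2 chain equatorial), which is 2S; the closest known reaction types are the cinchona primary-amine iminium-catalysed Michael addition of 4-hydroxycoumarin-type cyclic 1,3-dicarbonyls to enones, vinylogous-iminium 1,6-additions to dienones, and amine-catalysed intramolecular oxa-Michael additions, combined here as a tandem 1,6-conjugate addition/oxa-Michael cascade.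

## Compound list

1 | 4-hydroxy-6-methyl-2H-pyran-2-one (triacetic acid lactone) | Cc1cc(O)cc(=O)o1 | starting material
2 | benzaldehyde | O=Cc1ccccc1 | starting material
3 | 4-hydroxy-6-(2-hydroxy-2-phenylethyl)-2H-pyran-2-one (racemic aldol adduct, not isolated) | OC(Cc1cc(O)cc(=O)o1)c1ccccc1 | intermediate
4 | 4-hydroxy-6-[(E)-2-phenylethenyl]-2H-pyran-2-one (styryl-2-pyranone) | O=c1cc(O)cc(/C=C/c2ccccc2)o1 | intermediate
5 | 4-phenylbutan-2-one (benzylacetone) | CC(=O)CCc1ccccc1 | starting material
6 | (E)-cinnamaldehyde [(2E)-3-phenylprop-2-enal] | O=C/C=C/c1ccccc1 | starting material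
7 | alnustone [(4E,6E)-1,7-diphenylhepta-4,6-dien-3-one] | O=C(CCc1ccccc1)/C=C/C=C/c1ccccc1 | intermediate
8 | 4-hydroxy-3-[(1S,3E)-5-oxo-1,7-diphenylhept-3-en-1-yl]-6-[(E)-2-phenylethenyl]-2H-pyran-2-one (not isolated; present in the flask mainly as its iminium ion with the catalyst, drawn as the free ketone) | O=C(CCc1ccccc1)/C=C/C[C@@H](c1ccccc1)c1c(O)cc(/C=C/c2ccccc2)oc1=O | intermediate
9 | katsumadain A [(2S,4S)-2-(2-oxo-4-phenylbutyl)-4-phenyl-7-[(E)-2-phenylethenyl]-3,4-dihydro-2H,5H-pyrano[4,3-b]pyran-5-one; 2,4-trans] | O=C(CCc1ccccc1)C[C@@H]1C[C@@H](c2ccccc2)c2c(cc(/C=C/c3ccccc3)oc2=O)O1 | target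

## Step count and risks

Total step count: 3. Longest linear sequence: 2 steps (1 → 4 → 9, or 5 → 7 → 9).

The three steps most likely to fail, most risky first:

**Step 3.** The attack may go to the β-carbon of 7 and stop at a warfarin-type 1,4-adduct. Iminium formation at a ketone flanked by a CH2CH2Ph group may be slow. Enantiocontrol at a carbon this far from the catalyst is unproven. The fallback sets out from 4 (with 6) and replaces the dienone by the enal, so that the C–C bond is made by a well-understood 1,4-addition. With (S)-2-[diphenyl(trimethylsilyloxy)methyl]pyrrolidine (20 mol%) and benzoic acid (20 mol%) in CH2Cl2 at rt, C3 of 4 adds to the β-carbon of the iminium ion of 6 from the face opposite the diphenyl(silyloxy)methyl group. The adduct is isolated as the lactol (4S)-2-hydroxy-4-phenyl-7-[(E)-2-phenylethenyl]-3,4-dihydro-2H,5H-pyrano[4,3-b]pyran-5-one F3 (anomer mixture). A Horner–Wadsworth–Emmons reaction of the open aldehyde form of F3 with commercial dimethyl (2-oxo-4-phenylbutyl)phosphonate (LiCl, DBU, MeCN, rt) then comes back to the route at enone 8. Enone 8 closes by oxa-Michael addition to 9 in the same flask under the basic conditions.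

**Step 1.** The dianion of 1 is poorly soluble and can give low conversion, and the polar product 4 is awkward to purify after the acid dehydration. The fallback sets out from 6 and builds the pyranone ring instead of functionalising it. The lithium dienolate of commercial 2,2,6-trimethyl-4H-1,3-dioxin-4-one (LiN(i-Pr)2, THF, −78 °C) adds through its γ-carbon to 6 to give racemic 6-[(3E)-2-hydroxy-4-phenylbut-3-en-1-yl]-2,2-dimethyl-4H-1,3-dioxin-4-one F1. MnO2 in CH2Cl2 oxidises the allylic alcohol to 2,2-dimethyl-6-[(3E)-2-oxo-4-phenylbut-3-en-1-yl]-4H-1,3-dioxin-4-one F2. Heating F2 in toluene at 110 °C expels acetone in a retro-hetero-Diels–Alder reaction, and the acylketene is trapped by the enol oxygen of the side-chain ketone. This closes the 4-hydroxy-2-pyranone ring and comes back to the route at 4.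

**Step 2.** Condensation on the methylene side of 5, double condensation, or amine addition to 6 can lower the yield of 7. The fallback sets out from 6 and fixes the regiochemistry by olefination instead of aldol chemistry. A Horner–Wadsworth–Emmons reaction of 6 with commercial dimethyl (2-oxo-4-phenylbutyl)phosphonate (LiCl, i-Pr2NEt, MeCN, rt) forms the 4E alkene directly and comes back to the route at 7. No new compound is made on this way (F0).

Further compounds

F1 | step 1 | 6-[(3E)-2-hydroxy-4-phenylbut-3-en-1-yl]-2,2-dimethyl-4H-1,3-dioxin-4-one (racemic) | CC1(C)OC(CC(O)/C=C/c2ccccc2)=CC(=O)O1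
F2 | step 1 | 2,2-dimethyl-6-[(3E)-2-oxo-4-phenylbut-3-en-1-yl]-4H-1,3-dioxin-4-one | CC1(C)OC(CC(=O)/C=C/c2ccccc2)=CC(=O)O1
F0 | step 2 | none | none
F3 | step 3 | (4S)-2-hydroxy-4-phenyl-7-[(E)-2-phenylethenyl]-3,4-dihydro-2H,5H-pyrano[4,3-b]pyran-5-one (anomer mixture) | OC1C[C@@H](c2ccccc2)c2c(cc(/C=C/c3ccccc3)oc2=O)O1
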